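**Plan**

Ring numbering: C1 is the carbonyl between C2 (OMe) and C6 (side chain); C3 is CH, C4 is the second carbonyl, C5 is CH.
1. Cuts: after retro-oxidation the ring is cut at C4–C5 (retro-6π) and C1 is joined to C4 (retro-4π). This gives a 4-alkenyl-4-hydroxy-3-methoxycyclobutenone, which is then cut at C1–C6 (carbonyl addition).
2. Enabling feature: C4(=O)–C3H=C2(OMe)–C1(=O) is a contiguous, fully oxygenated four-carbon arc, which is methyl semisquarate. C6=C5 is a 1,1-disubstituted vinyl unit carrying the chain. The quinone is an isomer of their adduct less two hydrogens.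
3. Side-chain cuts: the vinyl unit comes from a terminal alkyne, the alkyne–CH2 bond from acetylide plus epoxide, and the chain bond from decyl Grignard plus epichlorohydrin.
4. Forward order: chain assembly (steps 1–4), semisquarate (step 5), union (step 6), silyl-to-acetate exchange (steps 7–8). The only ring of the target is formed in the last step (step 9).
5. Stereochemistry: the single stereocentre is C2 of (R)-epichlorohydrin, and its C–O bond is never broken.

Key step: step 9

Assumption: the ring carbinol carbon made in step 6 forms as a mixture of epimers. It is drawn without a descriptor and carried as such, because it becomes a carbonyl carbon in step 9.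

**Step 1**
Reactants: 1 (R)-epichlorohydrin; 2 decylmagnesium bromide
Product: 3 (R)-1-chlorotridecan-2-ol
Conditions: CuI (10 mol %), THF, −40 to 0 °C; aq NH4Cl
Reagents that add atoms: none
Why: Copper-catalysed Grignard opening of a terminal epoxide attacks the unsubstituted oxirane carbon faster than the C–Cl bond, and since no bond to the stereocentre is broken the configuration of 1 passes unchanged into 3.

**Step 2**
Reactants: 3 (R)-1-chlorotridecan-2-ol; 4 lithium acetylide–ethylenediamine complex
Product: 6 (R)-pentadec-1-yn-4-ol, via (R)-2-undecyloxirane 5 (not isolated)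
Conditions: 4 (3 equiv), DMSO, 0 °C to rt; H2O
Reagents that add atoms: none
Why: One equivalent of acetylide deprotonates the chlorohydrin, which closes to 5 by intramolecular Williamson displacement, and a further equivalent opens 5 at its CH2 terminus (SN2 epoxide alkynylation), so the C–O bond of the stereocentre stays intact.

**Step 3**
Reactants: 6 (R)-pentadec-1-yn-4-ol
Product: 7 (R)-2-iodopentadec-1-en-4-ol
Conditions: NaI (2 equiv), TMSCl (2 equiv), H2O (1 equiv), MeCN, 0 °C to rt
Reagents that add atoms: sodium iodide, [Na+].[I-]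
Why: HI generated in situ adds to the terminal alkyne in the Markovnikov sense (hydroiodination, well known for free homopropargylic alcohols) and should give the 2-iodo-1-alkene without touching the carbinol centre.

**Step 4**
Reactants: 7 (R)-2-iodopentadec-1-en-4-ol
Product: 8 (R)-triethyl[(2-iodopentadec-1-en-4-yl)oxy]silane
Conditions: TESCl, imidazole, CH2Cl2, 0 °C to rt
Reagents that add atoms: chlorotriethylsilane (TESCl), CC[Si](Cl)(CC)CC
Why: Standard silylation of a secondary alcohol masks the acidic proton for the lithiation, and the triethylsilyl ether can later be removed under buffered conditions.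

**Step 5**
Reactants: 9 dimethyl squarate
Product: 11 3-methoxycyclobut-3-ene-1,2-dione (methyl semisquarate), via 4-hydroxy-2,3-dimethoxycyclobut-2-en-1-one 10 (not isolated)
Conditions: LiAlH(Ot-Bu)3 (1.05 equiv), THF, −78 to −20 °C; 2 M HCl; then conc. HCl (cat.), CH2Cl2, rt
Reagents that add atoms: water, O
Why: The bulky hydride reduces one squarate carbonyl in 1,2-fashion and stops there, and acid then ionises the allylic hydroxyl of 10 to a methoxy-stabilised cyclobutenyl cation whose hydrolysis expels methanol (the standard 1,2-addition/acid hydrolysis route from squarate esters to 3-alkoxycyclobutenediones).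

**Step 6**
Reactants: 8 (R)-triethyl[(2-iodopentadec-1-en-4-yl)oxy]silane; 11 3-methoxycyclobut-3-ene-1,2-dione
Product: 13 4-hydroxy-3-methoxy-4-[(4R)-4-(triethylsilyloxy)pentadec-1-en-2-yl]cyclobut-2-en-1-one, via alkenyllithium 12 (not isolated)
Conditions: t-BuLi (2.0 equiv), Et2O, −78 °C; cannulated into 11 (1.2 equiv), THF, −78 °C; aq NH4Cl at −78 °C
Reagents that add atoms: none
Why: Iodine–lithium exchange gives 12, which as a hard nucleophile adds 1,2 to the carbonyl next to the methoxy-bearing carbon because the other carbonyl is deactivated as a vinylogous ester (the usual regiochemistry of organolithium addition to alkoxycyclobutenediones), and the new carbinol centre is not controlled and need not be.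

**Step 7**
Reactants: 13 4-hydroxy-3-methoxy-4-[(4R)-4-(triethylsilyloxy)pentadec-1-en-2-yl]cyclobut-2-en-1-one
Product: 14 4-hydroxy-4-[(4R)-4-hydroxypentadec-1-en-2-yl]-3-methoxycyclobut-2-en-1-one
Conditions: HF·pyridine, pyridine, THF, 0 °C
Reagents that add atoms: none
Why: Buffered fluoride cleavage of a triethylsilyl ether proceeds at 0 °C, where the tertiary cyclobutenol, the vinylogous ester and the 1,1-disubstituted alkene should be inert.

**Step 8**
Reactants: 14 4-hydroxy-4-[(4R)-4-hydroxypentadec-1-en-2-yl]-3-methoxycyclobut-2-en-1-one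
Product: 15 (4R)-2-(1-hydroxy-2-methoxy-4-oxocyclobut-2-en-1-yl)pentadec-1-en-4-yl acetate
Conditions: Ac2O (1.5 equiv), pyridine, CH2Cl2, 0 °C to rt (no DMAP)
Reagents that add atoms: acetic anhydride, CC(=O)OC(C)=O
Why: Acylation without a nucleophilic catalyst distinguishes the secondary alcohol from the hindered tertiary cyclobutenol (chemoselective acetylation), with retention at the stereocentre because only the O–H bond reacts.

**Step 9**
Reactants: 15 (4R)-2-(1-hydroxy-2-methoxy-4-oxocyclobut-2-en-1-yl)pentadec-1-en-4-yl acetate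
Product: 19 (2R)-1-(5-methoxy-3,6-dioxocyclohexa-1,4-dien-1-yl)tridecan-2-yl acetate (target), via dienylketene 16 (not isolated), via cyclohexadienone 17 (not isolated), via hydroquinone 18 (not isolated)
Conditions: PhMe (0.02 M, degassed), 110 °C; cool to rt, then Ag2O (2 equiv), Na2SO4, rt
Reagents that add atoms: none
Why: Heating cleaves the strained C(=O)–C(OH) bond by a conrotatory 4π electrocyclic opening to dienylketene 16, which closes by a disrotatory 6π electrocyclisation between the ketene carbon and the terminal =CH2 to cyclohexadienone 17, which enolises to hydroquinone 18, from which Ag2O removes two hydrogens to give 19. The closest known reaction type is the Moore–Liebeskind ring expansion of 4-alkenyl-4-hydroxycyclobutenones to hydroquinones and quinones. The six-membered carbocycle is closed in the 6π electrocyclic mode, forming the C4–C5 bond, with all six ring atoms already at or near their final oxidation level. No new stereocentre is formed: the epimeric carbinol carbon becomes the C1 carbonyl, and the acetoxy-bearing centre lies outside the pericyclic array under neutral conditions, so it stays R. The step needs torquoselectivity, which the donor hydroxyl secures by rotating outward and thereby turning the alkenyl group inward, cis to the ketene. It also needs the 2,6-substitution pattern, which is fixed by the connectivity of 15 (the methoxy carbon is bonded to the carbinol carbon that carries the branched alkenyl carbon), so no isomeric quinone can arise, and the acetate is inert to the thermolysis and to Ag2O.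

**Compound list**

| No. | Name | SMILES | Role |
|---|---|---|---|
| 1 | (R)-epichlorohydrin | ClC[C@H]1CO1 | starting material |
| 2 | decylmagnesium bromide | CCCCCCCCCC[Mg]Br | starting material |
| 3 | (R)-1-chlorotridecan-2-ol | CCCCCCCCCCC[C@H](CCl)O | intermediate |
| 4 | lithium acetylide–ethylenediamine complex | [Li]C#C.NCCN | starting material |
| 5 | (R)-2-undecyloxirane | CCCCCCCCCCC[C@@H]1CO1 | intermediate |
| 6 | (R)-pentadec-1-yn-4-ol | CCCCCCCCCCC[C@H](CC#C)O | intermediate |
| 7 | (R)-2-iodopentadec-1-en-4-ol | CCCCCCCCCCC[C@H](CC(I)=C)O | intermediate |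
| 8 | (R)-triethyl[(2-iodopentadec-1-en-4-yl)oxy]silane | CCCCCCCCCCC[C@H](CC(I)=C)O[Si](CC)(CC)CC | intermediate |
| 9 | dimethyl squarate (3,4-dimethoxycyclobut-3-ene-1,2-dione) | COC1=C(OC)C(=O)C1=O | starting material |
| 10 | 4-hydroxy-2,3-dimethoxycyclobut-2-en-1-one (racemic) | COC1=C(OC)C(=O)C1O | intermediate |
| 11 | 3-methoxycyclobut-3-ene-1,2-dione (methyl semisquarate) | COC1=CC(=O)C1=O | intermediate |
| 12 | [(4R)-4-(triethylsilyloxy)pentadec-1-en-2-yl]lithium | CCCCCCCCCCC[C@H](CC([Li])=C)O[Si](CC)(CC)CC | intermediate |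
| 13 | 4-hydroxy-3-methoxy-4-[(4R)-4-(triethylsilyloxy)pentadec-1-en-2-yl]cyclobut-2-en-1-one (epimers at ring carbinol) | CCCCCCCCCCC[C@H](CC(=C)C1(O)C(OC)=CC1=O)O[Si](CC)(CC)CC | intermediate |
| 14 | 4-hydroxy-4-[(4R)-4-hydroxypentadec-1-en-2-yl]-3-methoxycyclobut-2-en-1-one (epimers at ring carbinol) | CCCCCCCCCCC[C@H](CC(=C)C1(O)C(OC)=CC1=O)O | intermediate |
| 15 | (4R)-2-(1-hydroxy-2-methoxy-4-oxocyclobut-2-en-1-yl)pentadec-1-en-4-yl acetate (epimers at ring carbinol) | CCCCCCCCCCC[C@H](CC(=C)C1(O)C(OC)=CC1=O)OC(C)=O | intermediate |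
| 16 | (4R)-2-[(1Z)-1-hydroxy-2-methoxy-4-oxobuta-1,3-dien-1-yl]pentadec-1-en-4-yl acetate (dienylketene) | CCCCCCCCCCC[C@H](CC(=C)/C(O)=C(OC)\C=C=O)OC(C)=O | intermediate |
| 17 | 5-[(2R)-2-acetoxytridecyl]-4-hydroxy-3-methoxycyclohexa-2,4-dien-1-one | CCCCCCCCCCC[C@H](CC1=C(O)C(OC)=CC(=O)C1)OC(C)=O | intermediate |
| 18 | (2R)-1-(2,5-dihydroxy-3-methoxyphenyl)tridecan-2-yl acetate | CCCCCCCCCCC[C@H](Cc1cc(O)cc(OC)c1O)OC(C)=O | intermediate |
| 19 | (2R)-1-(5-methoxy-3,6-dioxocyclohexa-1,4-dien-1-yl)tridecan-2-yl acetate | CCCCCCCCCCC[C@H](CC1=CC(=O)C=C(OC)C1=O)OC(C)=O | target |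

**Step count**

- Total step count: 9
- Longest linear sequence: 8 (steps 1, 2, 3, 4, 6, 7, 8, 9)

**Steps most likely to fail**

**Step 6.**
- What may go wrong: conjugate addition or proton abstraction at the unsubstituted ring carbon of the semisquarate may compete with carbonyl addition. O-to-C silyl migration in the alkenyllithium may also occur before it is consumed.
- The fallback sets out from 6 and comes back at 19. It builds the same ring without a carbanion and without a protecting group.
- Compound 6 is acetylated (Ac2O, pyridine, DMAP) to (R)-pentadec-1-yn-4-yl acetate F1.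
- [2+2] cycloaddition with dichloroketene (Cl3CCOCl, Zn–Cu, Et2O/DME) gives (R)-1-(4,4-dichloro-3-oxocyclobut-1-en-1-yl)tridecan-2-yl acetate F2.
- Zn, AcOH and TMEDA in EtOH remove both chlorines to give (R)-1-(3-oxocyclobut-1-en-1-yl)tridecan-2-yl acetate F3.
- Danheiser benzannulation with methoxyacetylene (PhMe, sealed tube, 80 then 120 °C; 4π opening, ketene–alkyne [2+2], 4π opening, 6π closure) gives (R)-1-(3-hydroxy-5-methoxyphenyl)tridecan-2-yl acetate F4.
- Teuber oxidation with Fremy's salt (KH2PO4 buffer, acetone–water) introduces the oxygen para to the phenol, between the methoxy and alkyl groups, to give 19.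

**Step 7.**
- What may go wrong: after loss of the silyl group the freed secondary hydroxyl may add to the methoxy-bearing ring carbon and expel methanol, closing a six-membered enol ether. Ring opening of the cyclobutenol under fluoride or acid is a second possibility.
- The fallback sets out from 13 and comes back at 19. It moves the ring formation ahead of the protecting-group exchange.
- Compound 13 is heated in degassed toluene as in step 9 to 3-methoxy-5-[(2R)-2-(triethylsilyloxy)tridecyl]benzene-1,4-diol F5.
- This is oxidised in the same flask with Ag2O to 2-methoxy-6-[(2R)-2-(triethylsilyloxy)tridecyl]-1,4-benzoquinone F6.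
- Aqueous HF in MeCN gives 2-[(2R)-2-hydroxytridecyl]-6-methoxy-1,4-benzoquinone F7.
- Ac2O/pyridine at 0 °C then gives 19.

**Step 9.**
- What may go wrong: the monosubstituted ketene may oligomerise or be intercepted before it closes. The unprotected hydroquinone may also suffer redox scrambling or over-oxidation during the one-flask oxidation.
- The fallback sets out from 15 and comes back at 19. It separates ring formation from oxidation by way of a stable phenol.
- The tertiary carbinol of 15 is O-methylated (MeI, Ag2O, MeCN) to (4R)-2-(1,2-dimethoxy-4-oxocyclobut-2-en-1-yl)pentadec-1-en-4-yl acetate F8.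
- Thermolysis in toluene gives the isolable (2R)-1-(5-hydroxy-2,3-dimethoxyphenyl)tridecan-2-yl acetate F9.
- Oxidative demethylation of this p-methoxyphenol with ceric ammonium nitrate (MeCN–H2O, 0 °C) gives 19.

**Further compounds**

F1 | step 6 | (R)-pentadec-1-yn-4-yl acetate | CCCCCCCCCCC[C@H](CC#C)OC(C)=O
F2 | step 6 | (R)-1-(4,4-dichloro-3-oxocyclobut-1-en-1-yl)tridecan-2-yl acetate | CCCCCCCCCCC[C@H](CC1=CC(=O)C1(Cl)Cl)OC(C)=O
F3 | step 6 | (R)-1-(3-oxocyclobut-1-en-1-yl)tridecan-2-yl acetate | CCCCCCCCCCC[C@H](CC1=CC(=O)C1)OC(C)=O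
F4 | step 6 | (R)-1-(3-hydroxy-5-methoxyphenyl)tridecan-2-yl acetate | CCCCCCCCCCC[C@H](Cc1cc(O)cc(OC)c1)OC(C)=O
F5 | step 7 | 3-methoxy-5-[(2R)-2-(triethylsilyloxy)tridecyl]benzene-1,4-diol | CCCCCCCCCCC[C@H](Cc1cc(O)cc(OC)c1O)O[Si](CC)(CC)CC
F6 | step 7 | 2-methoxy-6-[(2R)-2-(triethylsilyloxy)tridecyl]-1,4-benzoquinone | CCCCCCCCCCC[C@H](CC1=CC(=O)C=C(OC)C1=O)O[Si](CC)(CC)CC
F7 | step 7 | 2-[(2R)-2-hydroxytridecyl]-6-methoxy-1,4-benzoquinone | CCCCCCCCCCC[C@H](CC1=CC(=O)C=C(OC)C1=O)O
F8 | step 9 | (4R)-2-(1,2-dimethoxy-4-oxocyclobut-2-en-1-yl)pentadec-1-en-4-yl acetate | CCCCCCCCCCC[C@H](CC(=C)C1(OC)C(OC)=CC1=O)OC(C)=O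
F9 | step 9 | (2R)-1-(5-hydroxy-2,3-dimethoxyphenyl)tridecan-2-yl acetate | CCCCCCCCCCC[C@H](Cc1cc(O)cc(OC)c1OC)OC(C)=O
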